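**Retrosynthetic overview**

1. The quinone comes from Teuber oxidation of a 2,6-disubstituted phenol; no ring is built, since the six-membered ring is carried intact from o-cresol and oxidised last.
2. The (8'R,9'R)-syn-diol comes from Felkin–Anh reduction of an (8'R)-8'-silyloxy-9'-ketone.
3. The C8'–C9' bond and the C8' stereocentre come from a chiral triazolylidene-catalysed cross silyl benzoin between a geranial-derived acylsilane and a C8' enal (key step, proposed new method).
4. The enal comes from SeO2 oxidation of the terminal (E)-methyl of ortho-geranylated o-cresol; the acylsilane comes from geranial by PhMe2SiLi addition and oxidation.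

Locants: the side chain is numbered C1' (ring-bound CH2) to C16'; in the hexadecatetraene names of 10–13 the same carbons carry the unprimed locants 1–16.

Assumption: geranial is bought as the pure (2E)-isomer, not as the E/Z citral mixture.

**Route**

Step 1
Reactants: 1 o-cresol (2-methylphenol); 2 geranyl bromide ((2E)-1-bromo-3,7-dimethylocta-2,6-diene)
Product: 3 2-[(2E)-3,7-dimethylocta-2,6-dien-1-yl]-6-methylphenol
Conditions: NaH (1.0 equiv), toluene, 0 → 23 °C; then 2 (0.8 equiv), 23 °C, 16 h
Reagents that add atoms: none
Why: Ortho-selective C-allylation of a sodium phenoxide in a non-polar medium (Claisen-type C-alkylation): the contact ion-pair aggregate shields oxygen and delivers the primary allylic bromide by SN2 to the only free ortho carbon, keeping the 2E alkene; no stereocentre is formed.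

Step 2
Reactants: 3 2-[(2E)-3,7-dimethylocta-2,6-dien-1-yl]-6-methylphenol
Product: 4 tert-butyl{2-[(2E)-3,7-dimethylocta-2,6-dien-1-yl]-6-methylphenoxy}dimethylsilane
Conditions: NaH, THF, 0 °C; TBSCl, 23 °C
Reagents that add atoms: tert-butyldimethylsilyl chloride, CC(C)(C)[Si](C)(C)Cl
Why: O-silylation of the hindered phenoxide masks the acidic OH, which would otherwise quench the carbene and hydride steps and could close a chroman onto the 2',3'-alkene under the acidic SeO2 conditions.

Step 3
Reactants: 4 tert-butyl{2-[(2E)-3,7-dimethylocta-2,6-dien-1-yl]-6-methylphenoxy}dimethylsilane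
Product: 6 (2E,6E)-8-[2-(tert-butyldimethylsilyloxy)-3-methylphenyl]-2,6-dimethylocta-2,6-dienal, via allylic alcohol 5 (not isolated)
Conditions: SeO2 (0.3 equiv), t-BuOOH (3 equiv), salicylic acid (0.1 equiv), CH2Cl2, 0 → 23 °C; filter, then MnO2 (15 equiv), CH2Cl2, 23 °C
Reagents that add atoms: tert-butyl hydroperoxide, CC(C)(C)OO (its oxygen is passed on by catalytic selenium dioxide, O=[Se]=O)
Why: Catalytic SeO2 allylic oxidation (ene reaction, then [2,3]-sigmatropic shift) attacks the (E)-methyl of the terminal, least hindered trisubstituted alkene, so the 6'E geometry is fixed by mechanism; MnO2 converges the alcohol/aldehyde mixture to the enal.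

Step 4
Reactants: 7 geranial ((2E)-3,7-dimethylocta-2,6-dienal)
Product: 8 rac-(2E)-1-[dimethyl(phenyl)silyl]-3,7-dimethylocta-2,6-dien-1-ol
Conditions: PhMe2SiLi (1.1 equiv, from PhMe2SiCl and Li, THF, 0 °C), THF, −78 °C, 20 min; AcOH (1.2 equiv), −78 °C
Reagents that add atoms: dimethylphenylsilyllithium, [Li][Si](C)(C)c1ccccc1
Why: 1,2-Addition of a silyllithium to the aldehyde (β,β-disubstitution blocks conjugate addition), with a cold acidic quench to prevent Brook rearrangement; the racemic carbinol is oxidised away in the next step.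

Step 5
Reactants: 8 rac-(2E)-1-[dimethyl(phenyl)silyl]-3,7-dimethylocta-2,6-dien-1-ol
Product: 9 (2E)-1-[dimethyl(phenyl)silyl]-3,7-dimethylocta-2,6-dien-1-one
Conditions: Dess–Martin periodinane (1.3 equiv), CH2Cl2, 0 °C, dark
Reagents that add atoms: none
Why: Dess–Martin oxidation of an α-hydroxysilane to the acylsilane under non-basic conditions, which avoids Brook rearrangement and E/Z isomerisation of the enoylsilane.

Step 6
Reactants: 6 (2E,6E)-8-[2-(tert-butyldimethylsilyloxy)-3-methylphenyl]-2,6-dimethylocta-2,6-dienal; 9 (2E)-1-[dimethyl(phenyl)silyl]-3,7-dimethylocta-2,6-dien-1-one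
Product: 10 (2E,6E,8R,10E)-1-[2-(tert-butyldimethylsilyloxy)-3-methylphenyl]-8-{[dimethyl(phenyl)silyl]oxy}-3,7,11,15-tetramethylhexadeca-2,6,10,14-tetraen-9-one
Conditions: 9 (1.5 equiv), (5aS,10bR)-2-(pentafluorophenyl)-5a,10b-dihydro-4H,6H-indeno[2,1-b][1,2,4]triazolo[4,3-d][1,4]oxazin-2-ium tetrafluoroborate (15 mol %; its antipode is used if the sense of induction proves opposite), KN(SiMe3)2 (12 mol %), 4 Å molecular sieves, toluene, −20 → 23 °C
Reagents that add atoms: none
Why: Proposed new method: enantioselective carbene-catalysed cross silyl benzoin – the free triazolylidene adds to the C=O of acylsilane 9 and a [1,2]-Brook shift of SiMe2Ph from C to O gives an O-silyl Breslow intermediate (an acyl-anion equivalent formed only from 9, because aldehyde 6 has no Brook pathway and, being α-branched, is a poor Breslow donor); its carbinol carbon adds 1,2 to the aldehyde of 6 from the Si face inside the aminoindanol pocket (the γ-terminus is blocked by β,β-disubstitution), and 1,4-O→O silyl transfer then ejects the carbene, forming the C8–C9 bond and the (8R) stereocentre under catalyst control; the closest known reaction types are the cyanide- or metallophosphite-catalysed cross silyl benzoin and carbene-catalysed acyl-anion additions of acylsilanes (sila-Stetter), while an enantioselective carbene version and an enoylsilane/enal pair have not been shown.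

Step 7
Reactants: 10 (2E,6E,8R,10E)-1-[2-(tert-butyldimethylsilyloxy)-3-methylphenyl]-8-{[dimethyl(phenyl)silyl]oxy}-3,7,11,15-tetramethylhexadeca-2,6,10,14-tetraen-9-one
Product: 12 2-[(2E,6E,8R,9R,10E)-8,9-dihydroxy-3,7,11,15-tetramethylhexadeca-2,6,10,14-tetraen-1-yl]-6-methylphenol, via monosilyl diol 11 (not isolated)
Conditions: LiBH(s-Bu)3 (L-Selectride, 1.3 equiv), THF, −78 °C, 1 h; then Bu4NF (1 M in THF, 4 equiv), −78 → 23 °C; H2O
Reagents that add atoms: none
Why: Felkin–Anh (polar model) 1,2-reduction: with the bulky, non-chelating hydride the C8–OSi bond lies anti to the incoming hydride, which passes the C8–H and gives the 8,9-syn (threo) diol, i.e. 9R from 8R; β,β-disubstitution of the enone suppresses conjugate reduction, and fluoride then cleaves both silyl ethers in the same flask.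

Step 8
Reactants: 12 2-[(2E,6E,8R,9R,10E)-8,9-dihydroxy-3,7,11,15-tetramethylhexadeca-2,6,10,14-tetraen-1-yl]-6-methylphenol
Product: 13 2-[(2E,6E,8R,9R,10E)-8,9-dihydroxy-3,7,11,15-tetramethylhexadeca-2,6,10,14-tetraen-1-yl]-6-methylcyclohexa-2,5-diene-1,4-dione (CNP0159538.1)
Conditions: (KSO3)2NO (Fremy's salt, 2.5 equiv), aq. KH2PO4 (pH 6), acetone/H2O, 0 → 23 °C
Reagents that add atoms: potassium nitrosodisulfonate (Fremy's salt), [K+].[K+].[O]N(S(=O)(=O)[O-])S(=O)(=O)[O-]
Why: Teuber oxidation: two equivalents of the nitroxyl radical convert a 2,6-dialkylphenol with a free para position into the para-quinone under buffered, near-neutral conditions that leave the allylic diol and the four trisubstituted alkenes untouched; no stereocentre is affected.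

**Compound list**

1 | o-cresol (2-methylphenol) | Cc1ccccc1O | starting material
2 | geranyl bromide, (2E)-1-bromo-3,7-dimethylocta-2,6-diene | CC(C)=CCC/C(C)=C/CBr | starting material
3 | 2-[(2E)-3,7-dimethylocta-2,6-dien-1-yl]-6-methylphenol | CC(C)=CCC/C(C)=C/Cc1cccc(C)c1O | intermediate
4 | tert-butyl{2-[(2E)-3,7-dimethylocta-2,6-dien-1-yl]-6-methylphenoxy}dimethylsilane | CC(C)=CCC/C(C)=C/Cc1cccc(C)c1O[Si](C)(C)C(C)(C)C | intermediate
5 | (2E,6E)-8-[2-(tert-butyldimethylsilyloxy)-3-methylphenyl]-2,6-dimethylocta-2,6-dien-1-ol | OC/C(C)=C/CC/C(C)=C/Cc1cccc(C)c1O[Si](C)(C)C(C)(C)C | intermediate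
6 | (2E,6E)-8-[2-(tert-butyldimethylsilyloxy)-3-methylphenyl]-2,6-dimethylocta-2,6-dienal | O=C/C(C)=C/CC/C(C)=C/Cc1cccc(C)c1O[Si](C)(C)C(C)(C)C | intermediate
7 | geranial, (2E)-3,7-dimethylocta-2,6-dienal | CC(C)=CCC/C(C)=C/C=O | starting material
8 | rac-(2E)-1-[dimethyl(phenyl)silyl]-3,7-dimethylocta-2,6-dien-1-ol | CC(C)=CCC/C(C)=C/C(O)[Si](C)(C)c1ccccc1 | intermediate
9 | (2E)-1-[dimethyl(phenyl)silyl]-3,7-dimethylocta-2,6-dien-1-one | CC(C)=CCC/C(C)=C/C(=O)[Si](C)(C)c1ccccc1 | intermediate
10 | (2E,6E,8R,10E)-1-[2-(tert-butyldimethylsilyloxy)-3-methylphenyl]-8-{[dimethyl(phenyl)silyl]oxy}-3,7,11,15-tetramethylhexadeca-2,6,10,14-tetraen-9-one | CC(C)=CCC/C(C)=C/C(=O)[C@H](O[Si](C)(C)c1ccccc1)/C(C)=C/CC/C(C)=C/Cc2cccc(C)c2O[Si](C)(C)C(C)(C)C | intermediate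
11 | (2E,6E,8R,9R,10E)-1-[2-(tert-butyldimethylsilyloxy)-3-methylphenyl]-8-{[dimethyl(phenyl)silyl]oxy}-3,7,11,15-tetramethylhexadeca-2,6,10,14-tetraen-9-ol | CC(C)=CCC/C(C)=C/[C@@H](O)[C@H](O[Si](C)(C)c1ccccc1)/C(C)=C/CC/C(C)=C/Cc2cccc(C)c2O[Si](C)(C)C(C)(C)C | intermediate
12 | 2-[(2E,6E,8R,9R,10E)-8,9-dihydroxy-3,7,11,15-tetramethylhexadeca-2,6,10,14-tetraen-1-yl]-6-methylphenol | CC(C)=CCC/C(C)=C/[C@@H](O)[C@H](O)/C(C)=C/CC/C(C)=C/Cc1cccc(C)c1O | intermediate
13 | 2-[(2E,6E,8R,9R,10E)-8,9-dihydroxy-3,7,11,15-tetramethylhexadeca-2,6,10,14-tetraen-1-yl]-6-methylcyclohexa-2,5-diene-1,4-dione | CC(C)=CCC/C(C)=C/[C@@H](O)[C@H](O)/C(C)=C/CC/C(C)=C/CC1=CC(=O)C=C(C)C1=O | target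

**Step count and risk**

Total: 8 steps. Longest linear sequence: 6 steps (steps 1, 2, 3, 6, 7, 8 from o-cresol); the acylsilane branch (steps 4, 5) joins at step 6.

Steps most likely to fail:

Step 6 (the proposed new carbene-catalysed cross silyl benzoin). Possible failures are diversion of the carbene onto aldehyde 6, protonation of the O-silyl Breslow intermediate back to geranial, low enantioselectivity, or E/Z erosion at C10=C11. The fallback sets out from 6 and 9 and uses the established chiral metallophosphite cross silyl benzoin. The lithium phosphite made from a TADDOL-derived cyclic H-phosphonate (10–20 mol %) and n-BuLi (same loading) in THF at 0 → 23 °C adds to the acylsilane. A [1,2]-Brook shift, addition to the aldehyde and 1,4-silyl transfer then release the phosphite. The TADDOL antipode is chosen for the 8R product. This replaces carbene umpolung by phosphite/lithium catalysis on the same partners and comes back to the route at 10 (no new compound, F0).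

Step 3 (SeO2 oxidation). Possible failures are competing oxidation at C4' or at the benzylic C1' of the internal alkene, over-oxidation, and low yield. The fallback sets out from 4 and installs the enal by olefin cross-metathesis instead of allylic oxidation: methacrolein (CC(=C)C=O, 8 equiv), second-generation Hoveyda–Grubbs catalyst RuCl2(H2IMes)(=CH-C6H4-2-O-i-Pr) (5 mol %), CH2Cl2, 40 °C. Only the terminal 2-methylprop-1-enyl end can enter the cycle; the internal trisubstituted alkene is inert. The (E)-2-methyl-enal forms directly, so the fallback comes back to the route at 6 (no new compound, F0).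

Step 7 (Felkin–Anh reduction with in-flask desilylation). Possible failures are a low syn:anti ratio, conjugate reduction, or epimerisation at C8. The fallback sets out from 10 and replaces substrate control by catalyst control: 2-methyl-CBS-oxazaborolidine (0.5 equiv; the antipode that furnishes 9R), catecholborane (1.5 equiv), toluene, −78 °C, giving 11, which is now isolated. The branched silyloxy-bearing carbon is expected to act as the larger group, with the face chosen by the catalyst enantiomer. Separate treatment with Bu4NF in THF then brings the fallback back to the route at 12 (no new compound, F0).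

**Further compounds**

F0 | step 6 | none | none
F0 | step 3 | none | none
F0 | step 7 | none | none
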